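**Same plateau.** Grey charges 0.075 M against green's 0.050 M at one loading, yet grey levels near 18.8 % and green near 19.0 %, while violet, with more free catalyst, ends at 22.1 %.

| flask | substrate | free catalyst | remark | time |
|---|---|---|---|---|
| green | 0.050 M | 0.061 mol% | run made earlier |  |
| amber | 0.050 M | 0.041 mol% | run made earlier |  |
| violet | 0.050 M | 0.091 mol% | run made earlier |  |
| grey | 0.075 M | 0.061 mol% | run made earlier |  |
| south-west | 0.050 M (fed, over 5.00 h) | 0.061 mol% | a stirred flask in which substrate is dosed at a steady rate over 5.00 h without added volume, worked up at 10 h | 10 h |
| south | 0.050 M | 0.061 mol% | one stirred flow tank at steady state, fed with the mixture as stated, mean residence time 10 h |  |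
| north-west | 0.050 M | 0.061 mol% | everything together in a closed stirred flask, run for 10 h | 10 h |

- green (time / h: product / %, substrate / %): 1.33: 18.2, 23.5; 2.50: 18.5, 6.3; 4.00: 19.0, 1.3; 5.00: 18.8, 0.1; 6.00: 19.0, 0.7
- amber (time / h: product / %, substrate / %): 1.50: 15.4, 19.6; 3.00: 15.9, 4.0; 5.00: 15.6, 0.2; 6.00: 16.3, 0.2; 8.00: 16.5, 0.1
- violet (time / h: product / %, substrate / %): 0.667: 16.7, 48.5; 2.00: 22.0, 11.8; 4.00: 22.7, 1.3; 6.00: 22.3, 0; 8.00: 22.1, 0.2
- grey (time / h: product / %, substrate / %): 0.667: 15.6, 48.3; 2.00: 18.9, 12.2; 4.00: 17.9, 1.4; 6.00: 18.8, 0; 8.00: 17.9, 0

(readings scatter by 0.3 percentage points)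

- the stated concentrations are those of everything mixed, before any reaction; amounts are the same in each set-up
- the feed brings no volume worth counting
- the earlier runs were made in a closed, stirred flask

- the set-up with the highest amount of product at the outlet or at the end, in percent of the substrate put in ("none" if the first two lie within 2 percentage points) (south-west / south / north-west / none)
- amount of product at the outlet or at the end, in percent of the substrate put in, south-west
- amount of product at the outlet or at the end, in percent of the substrate put in, south
- amount of product at the outlet or at the end, in percent of the substrate put in, north-west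

**The pool.** Substrate decays at 1.11 h⁻¹ in green, and at 2.00 h violet and grey hold 11.8 % and 12.2 % despite their different loadings and concentrations. At 6.00 h, 80.3 % of green's charge stands in neither column. I read that as a pool of intermediate, which free catalyst turns into product, and I take product to kill free catalyst.

**Fork number.** Follow one free catalyst molecule. Each time it either turns over or dies, and its chance of dying per turnover is p/(S·i), with p the product share and i the pool share. Summing the forks gives p×p = 2·S·ī·m, with m the loading and ī the mean pool share. Green gives p×p/(2m) = 29.6; amber gives 33.2, violet 26.8, so this holds roughly across loadings, violet's figure lying below amber's. Taking ī as 29.1 %, the midpoint of the pool at 1.33 h, gives S = 102, the selectivity factor.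

**My reckoning.** North-west has green's charge, so I put it on green's plateau. In the tank the shares stand still, so p×p = S·i·m, with i = 1 − s − p and s = 1/(1 + kτ), which gives 20.9 %. South-west's substrate arrives over 5.00 h, so by 1.33 h, the time I used in green, 26.6 % of it has come in; the midpoint of that share, put into the same formula, gives 12.8 %. The tank's lead of 1.9 percentage points lies inside 2 points, so I say none.

**The forecast.** It chose north-west, with 13 % for south-west, 6 % for south, which is less than my tank figure, and 18.9 % for north-west: “The batch wins”.

**The result.** South-west gives 7.23 %, south 22.2 % and north-west 19.0 %, so the best is south.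

    substrate → intermediate (k = 0.0180 min⁻¹)
    free catalyst + intermediate → free catalyst + product (k = 810 M⁻¹ min⁻¹)
    free catalyst + product → spent catalyst A (k = 5.50 M⁻¹ min⁻¹)
    free catalyst → spent catalyst B (k = 0.0140 min⁻¹)

**Using S.** With the 69.2 % of intermediate at south's outlet, S gives 20.7 % for the tank. Run backwards on south-west, 7.23 % asks for ī = 4.22 %, less than the 13.3 % I allowed. Turning into spent catalyst B alone gives free catalyst a half-life of 0.83 h, shorter than the 5.00 h of dosing.

The earlier runs and the new flask stem from a simulated flask from invented constants.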